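All runs were generated by integration from invented constants, noise included.

1. Take the charge of Q times the elapsed time as the clock of these flasks, with G held at 4.00 equiv. If each step joins two partners, the percentage of X should follow this product, called here the dose.

| flask | Q | G | remark | time |
|---|---|---|---|---|
| noon | 6.8 mM | 4 equiv | run made earlier |  |
| autumn | 170 mM | 4 equiv | run made earlier |  |
| theta | 12 mM | 4.00 equiv |  | 3.0 h |
| zeta | 25 mM | 4.00 equiv |  | 3.0 h |
| alpha | 50 mM | 4.00 equiv |  | 3.0 h |
| gamma | 100 mM | 4.00 equiv |  | 3.0 h |
| eta | 200 mM | 4.00 equiv |  | 3.0 h |

| run | time / h | X / % |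
|---|---|---|
| noon | 0.250 | 6.4 |
| noon | 0.417 | 8.8 |
| noon | 0.667 | 11.7 |
| noon | 1.00 | 16.8 |
| noon | 2.00 | 21.2 |
| noon | 3.00 | 24.3 |
| autumn | 0.250 | 36.6 |
| autumn | 0.417 | 31.8 |
| autumn | 0.667 | 23.4 |
| autumn | 1.00 | 15.6 |
| autumn | 2.00 | 3.8 |
| autumn | 3.00 | 1.3 |

(readings scatter by 1 percentage point)

- the numbers in the tables scatter by 1 percentage point (one standard deviation)
- a reading or a percentage of X counts all its forms, free or not
- the concentration of X that is asked is that of its free form alone
- "hardly changes" means that all values lie within two and a half points (for a concentration: within two and a half percent of the largest)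

* [X] (only what is free in solution) at the end for theta, zeta, alpha, gamma, eta, in this order
* the shape of the row from first to last (hardly changes / falls all the way / rises, then falls / rises all the way / falls, then rises)

2. At noon, X climbs to 24.3% at a dose of 73.4 M·s. In autumn, X stands at 36.6% at a dose of 153 M·s, then sinks to 1.3%. So along the dose, X is first made and later lost.

3. The concentration of X, all forms counted, is charge times percentage. So at a fixed time, if the percentage follows the dose, its logarithmic slope against charge, the local order, is 1 plus the slope of the percentage against dose. That concentration therefore turns where the second slope is minus 1.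

4. In powers of ten, autumn between 0.667 h and 1.00 h loses 0.176 decades of percentage over 0.176 decades of time, a slope of minus 1.00. The logarithmic midpoint of these two readings, scatter included, gives 500 M·s: the turning dose, the charge times time at which the percentage of X falls as fast as the dose grows.

5. Leave the time at 3.0 h, since the turning charge belongs to it: 46.3 mM. My reckoning counts all forms of X and takes free X to go the same way: a row that rises up to about that charge and falls beyond it.

6. The forecast differs: “Free X therefore falls along the row”, with 1.6 mM, 1.3 mM, 0.85 mM, 0.53 mM, 0.33 mM, so falls all the way.

7. The flasks give 2.48 mM, 3.68 mM, 3.85 mM, 2.83 mM, 1.01 mM: rises, then falls.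

    Q + G → X + D (k = 7.84 /M/h)
    G + X → L + D (k = 17.0 /M/h)
    G + L → E + D (k = 13.7 /M/h)
    Q + X ⇌ J, settled at all times (K = 59.0 /M)

The row of free X turns at a charge of Q of 39 mM, a dose of 421 M·s against the turning dose of 500 M·s read from autumn. In theta, at a dose of 130 M·s, the half-life of free X by G + X into L + D alone, concentrations as charged, is 0.85 h, short against 3.0 h, and X, bound forms counted, stands at 25.9% of the Q charged; in eta, at a charge above the turning charge, the local order of free X is −2.5.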